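**Assumption:** the target has no stereocentres, so no stereocontrol is needed; the racemic centres of 3, 4 and 5 are erased on aromatisation.

## Retrosynthetic overview

1. The target comes from global hydrogenolysis of a tetrabenzyl depside, which is disconnected at the aryl ester into a ring A acid and a ring B phenol.
2. Ring A acid: 4-O-benzylation, 2-O-methylation and saponification of methyl 2,4-dihydroxy-6-propylbenzoate.
3. Ring B phenol: the same benzoate by C3 formylation, dibenzylation, Baeyer–Villiger oxidation to the 3-OH, then methyl-to-benzyl ester exchange.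
4. The benzoate comes from aromatisation of a cyclohexane-1,3-dione made by intermolecular Michael addition of dimethyl malonate to (E)-hept-3-en-2-one with Claisen ring closure in the same flask (key C–C bond).
5. Ring order: one carbocycle is built in step 1, aromatised in step 2, and serves as the precursor of both ring A and ring B; no other ring is formed.

## Route

Step 1
Reactants: 1 dimethyl malonate; 2 (E)-hept-3-en-2-one
Product: 4 methyl 2,4-dioxo-6-propylcyclohexane-1-carboxylate (racemic; mainly enolised), via Michael adduct 3 (not isolated)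
Conditions: NaOMe (1.2 equiv), MeOH, reflux, 4 h; then aq. HCl, 0 °C
Reagents that add atoms: none
Why: Intermolecular Michael addition of the malonate anion to the enone β-carbon forms the key C–C bond, and the methyl-ketone enolate then closes the six-membered ring by intramolecular Claisen (Dieckmann) condensation, driven by the stabilised β-dicarbonyl enolate; the two racemic stereocentres are destroyed in step 2.

Step 2
Reactants: 4 methyl 2,4-dioxo-6-propylcyclohexane-1-carboxylate
Product: 6 methyl 2,4-dihydroxy-6-propylbenzoate, via bromodione 5 (not isolated)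
Conditions: Br2 (1.0 equiv), DMF, 0 °C, then 80 °C, 12 h
Reagents that add atoms: none
Why: α-Bromination of the enolised 1,3-dione followed by thermal dehydrobromination and tautomerisation gives the aromatic resorcylate (bromination–dehydrobromination aromatisation).

Step 3
Reactants: 6 methyl 2,4-dihydroxy-6-propylbenzoate
Product: 7 methyl 4-(benzyloxy)-2-hydroxy-6-propylbenzoate
Conditions: BnBr (1.05 equiv), K2CO3, acetone, reflux
Reagents that add atoms: benzyl bromide, BrCc1ccccc1
Why: Williamson etherification is selective for the 4-OH because the 2-OH is hydrogen-bonded to the ester carbonyl, less acidic and more hindered.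

Step 4
Reactants: 7 methyl 4-(benzyloxy)-2-hydroxy-6-propylbenzoate
Product: 8 methyl 4-(benzyloxy)-2-methoxy-6-propylbenzoate
Conditions: MeI (3 equiv), K2CO3, DMF, 50 °C
Reagents that add atoms: iodomethane, CI
Why: Williamson O-methylation of the remaining chelated phenol succeeds with excess MeI in a polar aprotic solvent.

Step 5
Reactants: 8 methyl 4-(benzyloxy)-2-methoxy-6-propylbenzoate
Product: 9 4-(benzyloxy)-2-methoxy-6-propylbenzoic acid
Conditions: KOH, DMSO/H2O (4:1), 90 °C; then cold aq. HCl to pH 3
Reagents that add atoms: potassium hydroxide, [K+].[OH-]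
Why: Saponification of the di-ortho-substituted ester needs poorly solvated hydroxide in aqueous DMSO; the aryl ethers are inert and cold acidification avoids decarboxylation.

Step 6
Reactants: 6 methyl 2,4-dihydroxy-6-propylbenzoate
Product: 11 methyl 3-formyl-2,4-dihydroxy-6-propylbenzoate, via chloro ether 10 (not isolated)
Conditions: Cl2CHOMe (1.1 equiv), TiCl4 (2.2 equiv), CH2Cl2, 0 °C to rt; then ice/aq. HCl; chromatography to remove any 5-formyl isomer
Reagents that add atoms: dichloromethyl methyl ether, COC(Cl)Cl; water, O
Why: Rieche formylation (electrophilic aromatic substitution) is directed by the titanium-bound phenoxides to C3, which is ortho to both oxygens and less hindered than C5 beside the propyl group; aqueous hydrolysis of the chloro ether releases the doubly hydrogen-bonded aldehyde.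

Step 7
Reactants: 11 methyl 3-formyl-2,4-dihydroxy-6-propylbenzoate
Product: 12 methyl 2,4-bis(benzyloxy)-3-formyl-6-propylbenzoate
Conditions: BnBr (2.5 equiv), K2CO3, DMF, 60 °C
Reagents that add atoms: benzyl bromide, BrCc1ccccc1
Why: Double Williamson etherification under forcing conditions alkylates both chelated phenols; the non-enolisable aldehyde and the ester are untouched.

Step 8
Reactants: 12 methyl 2,4-bis(benzyloxy)-3-formyl-6-propylbenzoate
Product: 14 methyl 2,4-bis(benzyloxy)-3-hydroxy-6-propylbenzoate, via aryl formate 13 (not isolated)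
Conditions: mCPBA (1.3 equiv), CH2Cl2, 0 °C to rt; aq. NaHCO3 wash; then K2CO3 (0.2 equiv), MeOH, rt
Reagents that add atoms: 3-chloroperoxybenzoic acid, OOC(=O)c1cccc(Cl)c1
Why: Baeyer–Villiger (Dakin-type) oxidation: the electron-rich di-ortho-alkoxy aryl group migrates to give the aryl formate, which mild methanolysis cleaves to the phenol without touching the hindered methyl ester.

Step 9
Reactants: 14 methyl 2,4-bis(benzyloxy)-3-hydroxy-6-propylbenzoate
Product: 15 2,4-bis(benzyloxy)-3-hydroxy-6-propylbenzoic acid
Conditions: KOH, DMSO/H2O (4:1), 90 °C, N2; then cold aq. HCl to pH 3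
Reagents that add atoms: potassium hydroxide, [K+].[OH-]
Why: Saponification as in step 5; the phenoxide is meta to the ester and does not deactivate it, and the benzyl ethers are stable to base.

Step 10
Reactants: 15 2,4-bis(benzyloxy)-3-hydroxy-6-propylbenzoic acid
Product: 16 benzyl 2,4-bis(benzyloxy)-3-hydroxy-6-propylbenzoate
Conditions: BnBr (1.05 equiv), KHCO3 (1.1 equiv), DMF, rt
Reagents that add atoms: benzyl bromide, BrCc1ccccc1
Why: Chemoselective SN2 alkylation of the carboxylate: hydrogencarbonate deprotonates the acid but not the phenol, so the 3-OH stays free.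

Step 11
Reactants: 9 4-(benzyloxy)-2-methoxy-6-propylbenzoic acid; 16 benzyl 2,4-bis(benzyloxy)-3-hydroxy-6-propylbenzoate
Product: 18 benzyl 2,4-bis(benzyloxy)-3-{[4-(benzyloxy)-2-methoxy-6-propylbenzoyl]oxy}-6-propylbenzoate, via mixed anhydride 17 (not isolated)
Conditions: (CF3CO)2O (3 equiv), toluene, rt
Reagents that add atoms: none
Why: Mixed-anhydride esterification: the electron-rich di-ortho-substituted acid forms a trifluoroacetic mixed anhydride (acylium-like, small linear electrophile) that acylates the only free phenol to form the depside ester.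

Step 12
Reactants: 18 benzyl 2,4-bis(benzyloxy)-3-{[4-(benzyloxy)-2-methoxy-6-propylbenzoyl]oxy}-6-propylbenzoate
Product: 19 2,4-dihydroxy-3-[(4-hydroxy-2-methoxy-6-propylbenzoyl)oxy]-6-propylbenzoic acid (CNP0482898.0)
Conditions: H2 (1 atm), 10% Pd/C, EtOAc, rt
Reagents that add atoms: none
Why: Catalytic hydrogenolysis removes the three benzyl ethers and the benzyl ester under neutral conditions that leave the aryl ester link, the methyl ether and the propyl chains intact and avoid acyl migration; no stereocentre is involved.

## Compound list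

1 | dimethyl malonate | COC(=O)CC(=O)OC | starting material
2 | (E)-hept-3-en-2-one | CCC/C=C/C(C)=O | starting material
3 | dimethyl 2-(2-oxoheptan-4-yl)propanedioate (racemic Michael adduct) | CCCC(CC(C)=O)C(C(=O)OC)C(=O)OC | intermediate (not isolated)
4 | methyl 2,4-dioxo-6-propylcyclohexane-1-carboxylate (racemic, mainly enol form) | CCCC1CC(=O)CC(=O)C1C(=O)OC | intermediate
5 | methyl 3-bromo-2,4-dioxo-6-propylcyclohexane-1-carboxylate (racemic) | CCCC1CC(=O)C(Br)C(=O)C1C(=O)OC | intermediate (not isolated)
6 | methyl 2,4-dihydroxy-6-propylbenzoate | CCCc1cc(O)cc(O)c1C(=O)OC | intermediate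
7 | methyl 4-(benzyloxy)-2-hydroxy-6-propylbenzoate | CCCc1cc(OCc2ccccc2)cc(O)c1C(=O)OC | intermediate
8 | methyl 4-(benzyloxy)-2-methoxy-6-propylbenzoate | CCCc1cc(OCc2ccccc2)cc(OC)c1C(=O)OC | intermediate
9 | 4-(benzyloxy)-2-methoxy-6-propylbenzoic acid | CCCc1cc(OCc2ccccc2)cc(OC)c1C(=O)O | intermediate
10 | methyl 3-[chloro(methoxy)methyl]-2,4-dihydroxy-6-propylbenzoate (titanium-bound in the flask) | CCCc1cc(O)c(C(Cl)OC)c(O)c1C(=O)OC | intermediate (not isolated)
11 | methyl 3-formyl-2,4-dihydroxy-6-propylbenzoate | CCCc1cc(O)c(C=O)c(O)c1C(=O)OC | intermediate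
12 | methyl 2,4-bis(benzyloxy)-3-formyl-6-propylbenzoate | CCCc1cc(OCc2ccccc2)c(C=O)c(OCc2ccccc2)c1C(=O)OC | intermediate
13 | methyl 2,4-bis(benzyloxy)-3-(formyloxy)-6-propylbenzoate | CCCc1cc(OCc2ccccc2)c(OC=O)c(OCc2ccccc2)c1C(=O)OC | intermediate (not isolated)
14 | methyl 2,4-bis(benzyloxy)-3-hydroxy-6-propylbenzoate | CCCc1cc(OCc2ccccc2)c(O)c(OCc2ccccc2)c1C(=O)OC | intermediate
15 | 2,4-bis(benzyloxy)-3-hydroxy-6-propylbenzoic acid | CCCc1cc(OCc2ccccc2)c(O)c(OCc2ccccc2)c1C(=O)O | intermediate
16 | benzyl 2,4-bis(benzyloxy)-3-hydroxy-6-propylbenzoate | CCCc1cc(OCc2ccccc2)c(O)c(OCc2ccccc2)c1C(=O)OCc1ccccc1 | intermediate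
17 | 4-(benzyloxy)-2-methoxy-6-propylbenzoic trifluoroacetic anhydride | CCCc1cc(OCc2ccccc2)cc(OC)c1C(=O)OC(=O)C(F)(F)F | intermediate (not isolated)
18 | benzyl 2,4-bis(benzyloxy)-3-{[4-(benzyloxy)-2-methoxy-6-propylbenzoyl]oxy}-6-propylbenzoate | CCCc1cc(OCc2ccccc2)cc(OC)c1C(=O)Oc1c(OCc2ccccc2)cc(CCC)c(C(=O)OCc2ccccc2)c1OCc1ccccc1 | intermediate
19 | 2,4-dihydroxy-3-[(4-hydroxy-2-methoxy-6-propylbenzoyl)oxy]-6-propylbenzoic acid | CCCc1cc(O)cc(OC)c1C(=O)Oc1c(O)cc(CCC)c(C(=O)O)c1O | target

## Step count and risk

Total steps: 12.
Longest linear sequence: 9 steps (1, 2, 6, 7, 8, 9, 10, 11, 12); the ring A branch (3, 4, 5) joins at step 11.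

Three steps most likely to fail:

**Step 6 (regioselectivity of the formylation).** Some C5-formyl isomer or diformylation may form and erode the yield. The fallback sets out from 7, already made for ring A. Magnesium-phenoxide-directed ortho-formylation (MgCl2, Et3N, paraformaldehyde, MeCN, reflux) can only attack C3, the single free position ortho to the only free OH. It gives methyl 4-(benzyloxy)-3-formyl-2-hydroxy-6-propylbenzoate F1. Benzylation of its remaining phenol (BnBr, K2CO3, DMF, 60 °C) comes back to the route at 12.

**Step 11 (depside coupling of two di-ortho-substituted partners).** The phenol of 16 is flanked by two benzyloxy groups, and the acidic medium may cause trifluoroacetylation or ring acylation. The fallback sets out from 9 and 16 and uses a preformed acyl chloride with a phenolate nucleophile under acid-free conditions. Acid 9 is converted with (COCl)2 and catalytic DMF in CH2Cl2 into 4-(benzyloxy)-2-methoxy-6-propylbenzoyl chloride F2. Phenol 16 is deprotonated with NaH in THF at 0 °C to sodium 2,6-bis(benzyloxy)-3-[(benzyloxy)carbonyl]-4-propylphenolate F3. Combining the two at 0 °C to rt comes back to the route at 18.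

**Step 2 (aromatisation).** Nuclear over-bromination and partial ester loss at 80 °C can lower the yield. The fallback sets out from 4 and makes over-bromination the intended path. Excess Br2 (3 equiv) in AcOH at rt aromatises and brominates both free ring positions, giving methyl 3,5-dibromo-2,4-dihydroxy-6-propylbenzoate F4. Hydrogenolytic debromination (H2, 10% Pd/C, NaOAc, MeOH, rt) then comes back to the route at 6.

## Further compounds

F1 | step 6 | methyl 4-(benzyloxy)-3-formyl-2-hydroxy-6-propylbenzoate | CCCc1cc(OCc2ccccc2)c(C=O)c(O)c1C(=O)OC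
F2 | step 11 | 4-(benzyloxy)-2-methoxy-6-propylbenzoyl chloride | CCCc1cc(OCc2ccccc2)cc(OC)c1C(Cl)=O
F3 | step 11 | sodium 2,6-bis(benzyloxy)-3-[(benzyloxy)carbonyl]-4-propylphenolate | CCCc1cc(OCc2ccccc2)c([O-])c(OCc2ccccc2)c1C(=O)OCc1ccccc1.[Na+]
F4 | step 2 | methyl 3,5-dibromo-2,4-dihydroxy-6-propylbenzoate | CCCc1c(Br)c(O)c(Br)c(O)c1C(=O)OC
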